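**Retrosynthetic overview** (atom numbers are those of the target, tricyclo[5.3.1.0^{1,5}]undecane numbering; ring A = C1/C11/C7/C8/C9/C10, ring B = C1/C11/C7/C6/C5, ring C = C1–C2–C3–C4–C5)
1. Target 11 ⇐ tricycle 10 by Markovnikov hydration of the C3 isopropenyl group (no skeletal change).
2. 10 ⇐ spiro-vinylcyclopropane 9 in one radical chain operation: the cyclopropane C1–C2–C3 opens at C1–C3 and takes up the prenyl carbons C5 and C4, so ring B and the cyclopentane ring C form together; C1, C5 and C3 are set under control of C7.
3. 9 ⇐ dienone 5 + (E)-1,4-dibromo-2-methylbut-2-ene 7 (double C-alkylation at C1, SN2 then SN2'); 5 ⇐ acylphloroglucinol 3 by enantioselective dearomative C-prenylation (C7, the only centre set by a chiral catalyst); 3 ⇐ 2-methylphloroglucinol 1 + isobutyryl chloride 2.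
4. Enabling feature: C1 is the ring-A carbon flanked by both ring ketones C10=O and C11=O. Its CH2 can therefore be spiro-annulated, and homolysis of the cyclopropane bond C1–C3 gives a 1,3-dicarbonyl-stabilised C1 radical that sits 1,3 to the C7 prenyl group across C11, at 5-exo distance from C5.
5. Ring order: ring A (the arene, dearomatised in step 2) → cyclopropane (step 4) → rings B and C together (step 5).

Key step: step 5

Remarks on the chemistry: (a) the ligand enantiomer in step 2 is the one that gives the (4S)-dienone. (b) β-Triketones are drawn as one enol tautomer.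

**Step 1**
Reactants: 1 2-methylbenzene-1,3,5-triol; 2 2-methylpropanoyl chloride
Product: 3 1-(2,4,6-trihydroxy-3-methylphenyl)-2-methylpropan-1-one
Conditions: AlCl3 (4 equiv), PhNO2/CH2Cl2, 0 → 40 °C; ice/aq. HCl
Reagents that add atoms: none
Why: Friedel–Crafts acylation of the strongly activated triol, whose two unsubstituted ring positions are equivalent, so a single C-acyl product should form and no stereocentre is created.

**Step 2**
Reactants: 3 1-(2,4,6-trihydroxy-3-methylphenyl)-2-methylpropan-1-one; 4 3-methylbut-2-en-1-yl acetate (prenyl acetate)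
Product: 5 (4S)-3-hydroxy-4-methyl-4-(3-methylbut-2-en-1-yl)-2-(2-methylpropanoyl)cyclohex-2-ene-1,5-dione
Conditions: Pd2(dba)3·CHCl3 (2.5 mol %), trans-N,N'-bis(2-diphenylphosphinobenzoyl)-1,2-diaminocyclohexane (7.5 mol %; enantiomer as required for the (4S) product), Et3N (1.2 equiv), PhMe, 0 °C → rt
Reagents that add atoms: none
Why: Tsuji–Trost asymmetric allylic alkylation run as an alkylative dearomatisation, in which the phloroglucinolate attacks the CH2 terminus of the π-prenylpalladium complex through its methyl-bearing carbon (the gem-dialkylation preference of C-alkylphloroglucinols, which leaves C1–H free), and the chiral diphosphine pocket, distinguishing the acyl-flanked from the H-flanked side of the ring, sets the quaternary centre C7.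

**Step 3**
Reactants: 6 2-methylbuta-1,3-diene (isoprene)
Product: 7 (2E)-1,4-dibromo-2-methylbut-2-ene
Conditions: Br2 (1.0 equiv), CH2Cl2, −25 → 0 °C
Reagents that add atoms: bromine, BrBr
Why: electrophilic 1,4-addition of bromine to a conjugated diene through the allylic cation, the (E)-1,4-dibromide being the thermodynamic adduct.

**Step 4**
Reactants: 5 (4S)-dienone; 7 (2E)-1,4-dibromo-2-methylbut-2-ene
Product: 9 (7S)-6-hydroxy-7-methyl-7-(3-methylbut-2-en-1-yl)-5-(2-methylpropanoyl)-1-(prop-1-en-2-yl)spiro[2.5]oct-5-ene-4,8-dione (spiro-vinylcyclopropane; cyclopropane diastereomers), via C1-alkylated allylic bromide 8 (not isolated)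
Conditions: NaOMe (3.1 equiv), MeOH, −10 °C; 7 (1.05 equiv) added slowly, −10 °C → rt; 1 M HCl
Reagents that add atoms: none
Why: spiro-annulation of a cyclic 1,3-dicarbonyl CH2 with an (E)-1,4-dihalobut-2-ene, in which the dianion of 5 is C-alkylated at C1 by the prenyl-type CH2Br of 7 (protic solvent and sodium counter-ion favour carbon) and the regenerated enolate closes the three-membered ring by 3-exo SN2' displacement of the second bromide (the E geometry forbids direct five-ring SN2 closure), as known for indane-1,3-dione and malonate-type nucleophiles; the two new cyclopropane stereocentres need no control because both are erased in step 5.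

**Step 5**
Reactants: 9 spiro-vinylcyclopropane
Product: 10 (1S,3R,5S,7S)-8-hydroxy-4,4,7-trimethyl-9-(2-methylpropanoyl)-3-(prop-1-en-2-yl)tricyclo[5.3.1.0^{1,5}]undec-8-ene-10,11-dione
Conditions: (PhS)2 (0.3 equiv), AIBN (0.1 equiv), PhH (0.01 M, degassed), hν (sunlamp), 45 °C; SiO2 chromatography to remove the C3 epimer
Reagents that add atoms: none
Why: PhS• adds reversibly to the isopropenyl CH2, the cyclopropylcarbinyl radical opens the C1–C3 bond to the C1 radical stabilised by the C10 and C11 carbonyls, this radical closes ring B by 5-exo-trig attack on C5 of the C7 prenyl group, and the tertiary C4 radical closes ring C by 5-exo-trig attack on C3 of the transient allyl sulfide, after which β-scission expels PhS• and restores the isopropenyl group, so that the cyclopropane C1–C2–C3 has grown by C5 and C4 into the cyclopentane. The closest known reaction is the thiyl-radical-catalysed vinylcyclopropane–alkene [3+2] cycloaddition of 1,1-diacyl-2-vinylcyclopropanes, here intramolecular, and the two ring closures are the 5-exo/5-exo bicyclisation known for C1 radicals of dearomatised prenylated acylphloroglucinols. C1 and C5 are controlled by C7: the prenyl tether can reach the planar C1 radical only from its own face, and the CMe2 terminus should turn exo, away from the C8–C9–C10 bridge. C3 is set in the second closure, where the alkene terminus carrying the bulky PhSCH2 group is expected to turn toward the open exo side near C11 and so place H-3 cis to H-5; this preference may be modest, so a C3 epimer is expected and removed. The step needs ring opening toward C1 and not C2 (secured by the two flanking carbonyls) and productive reaction only at the vinylcyclopropane (thiyl addition to the prenyl alkene is reversible and leads nowhere), and a disulfide rather than a thiol is used so that the C1 and C4 radicals cyclise before they are reduced.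

**Step 6**
Reactants: 10 isopropenyl tricycle
Product: 11 (1S,3S,5S,7S)-8-hydroxy-3-(2-hydroxypropan-2-yl)-4,4,7-trimethyl-9-(2-methylpropanoyl)tricyclo[5.3.1.0^{1,5}]undec-8-ene-10,11-dione
Conditions: Co(acac)2 (0.3 equiv), PhSiH3 (2.5 equiv), O2 (1 atm), THF, 0 °C → rt
Reagents that add atoms: dioxygen, O=O
Why: Mukaiyama hydration, in which hydrogen-atom transfer from a cobalt hydride to the 1,1-disubstituted alkene gives the tertiary radical that is trapped by O2 and reduced to the tertiary alcohol with Markovnikov regiochemistry; no stereocentre is formed or touched, the tetrasubstituted conjugated enol of ring A should not accept the hydrogen atom, and the substrate's β-triketone is itself a β-diketonate-type ligand compatible with the catalyst.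

**Compound list**
1 | 2-methylbenzene-1,3,5-triol (2-methylphloroglucinol) | Cc1c(O)cc(O)cc1O | starting material
2 | 2-methylpropanoyl chloride (isobutyryl chloride) | CC(C)C(Cl)=O | starting material
3 | 1-(2,4,6-trihydroxy-3-methylphenyl)-2-methylpropan-1-one | CC(C)C(=O)c1c(O)cc(O)c(C)c1O | intermediate
4 | 3-methylbut-2-en-1-yl acetate (prenyl acetate) | CC(=O)OCC=C(C)C | starting material
5 | (4S)-3-hydroxy-4-methyl-4-(3-methylbut-2-en-1-yl)-2-(2-methylpropanoyl)cyclohex-2-ene-1,5-dione | CC(C)C(=O)C1=C(O)[C@](C)(CC=C(C)C)C(=O)CC1=O | intermediate
6 | 2-methylbuta-1,3-diene (isoprene) | C=CC(C)=C | starting material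
7 | (2E)-1,4-dibromo-2-methylbut-2-ene | BrC/C(C)=C/CBr | intermediate
8 | (4S)-6-[(2E)-4-bromo-3-methylbut-2-en-1-yl]-3-hydroxy-4-methyl-4-(3-methylbut-2-en-1-yl)-2-(2-methylpropanoyl)cyclohex-2-ene-1,5-dione (C6 epimers) | CC(C)C(=O)C1=C(O)[C@](C)(CC=C(C)C)C(=O)C(C/C=C(\C)CBr)C1=O | intermediate (not isolated)
9 | (7S)-6-hydroxy-7-methyl-7-(3-methylbut-2-en-1-yl)-5-(2-methylpropanoyl)-1-(prop-1-en-2-yl)spiro[2.5]oct-5-ene-4,8-dione (cyclopropane diastereomers) | CC(C)C(=O)C1=C(O)[C@](C)(CC=C(C)C)C(=O)C2(CC2C(C)=C)C1=O | intermediate
10 | (1S,3R,5S,7S)-8-hydroxy-4,4,7-trimethyl-9-(2-methylpropanoyl)-3-(prop-1-en-2-yl)tricyclo[5.3.1.0^{1,5}]undec-8-ene-10,11-dione | CC(C)C(=O)C1=C(O)[C@]2(C)C[C@H]3C(C)(C)[C@@H](C(C)=C)C[C@@]3(C1=O)C2=O | intermediate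
11 | (1S,3S,5S,7S)-8-hydroxy-3-(2-hydroxypropan-2-yl)-4,4,7-trimethyl-9-(2-methylpropanoyl)tricyclo[5.3.1.0^{1,5}]undec-8-ene-10,11-dione | CC(C)C(=O)C1=C(O)[C@]2(C)C[C@H]3C(C)(C)[C@@H](C(C)(C)O)C[C@@]3(C1=O)C2=O | target

**Step count:** 6 steps in total. **Longest linear sequence:** 5 steps (1 → 2 → 4 → 5 → 6); step 3 is a one-step branch.

**Steps most likely to fail**

Step 5. After ring opening, the C1 radical may be reduced, or may close through a carbonyl oxygen onto its own allyl sulfide (a radical Cloke–Wilson-type isomerisation to the 2-isopropenyl-dihydrofuran), faster than it adds to C5. The second closure may also show poor facial selectivity at C3. The fallback sets out from 5. C-prenylation at C1 (prenyl bromide, NaOMe, MeOH, 0 °C) should give (4S)-3-hydroxy-4-methyl-4,6-bis(3-methylbut-2-en-1-yl)-2-(2-methylpropanoyl)cyclohex-2-ene-1,5-dione F1. One-electron oxidation of its enol (PhI(OAc)2, TEMPO, THF, −78 °C, or Mn(OAc)3·2H2O/Cu(OAc)2, AcOH) generates the same C1 radical, which should undergo the 5-exo/5-exo bicyclisation, the final tertiary radical being oxidised to the isopropenyl group. This comes back to the route at 10. It is known radical chemistry for this compound class, but it abandons the ring-expansion logic and is held only as a reserve; C3 epimers would again have to be separated.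

Step 4. The ambident dianion may attack through oxygen or at the methallyl-type terminus of the unsymmetrical dibromide (leading to the 1-methyl-1-vinyl cyclopropane), and 8 may close through a carbonyl oxygen (5-exo) instead of through C1. The fallback sets out from 5. Allylation with 2-methyl-2-vinyloxirane under zerovalent-palladium catalysis (Pd(PPh3)4, THF, 0 °C) should give (4S)-3-hydroxy-6-[(2E)-4-hydroxy-3-methylbut-2-en-1-yl]-4-methyl-4-(3-methylbut-2-en-1-yl)-2-(2-methylpropanoyl)cyclohex-2-ene-1,5-dione F2, because soft 1,3-dicarbonyl carbon nucleophiles open the π-allyl complex at the distal CH2 terminus, which fixes the regiochemistry. PBr3 (0.4 equiv, Et2O, −20 °C) should then convert the primary allylic alcohol into bromide 8, where the fallback comes back to the route. Ring closure to 9 is then run as a separate operation with NaH in PhMe/THF at 0 °C (tight ion pair, no protic solvent), which should favour carbon over oxygen.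

Step 2. Enantioselectivity may be low because the two flanks of the ring differ only remotely; prenylation may compete at the unsubstituted carbon or go twice; and the C-prenyl bond may re-ionise on palladium and erode the enantiomeric purity. The fallback sets out from 3. Classical alkylative dearomatisation (prenyl bromide, NaOMe, MeOH, 0 °C) should give racemic 3-hydroxy-4-methyl-4-(3-methylbut-2-en-1-yl)-2-(2-methylpropanoyl)cyclohex-2-ene-1,5-dione F3. This strong vinylogous acid is resolved by crystallisation of its 1-phenylethylammonium salt, the (4S)-enolate F4 (the amine enantiomer that crystallises with the (4S)-acid is to be chosen by trial). Release with dilute HCl comes back to the route at 5.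

**Further compounds**
F1 | step 5 | (4S)-3-hydroxy-4-methyl-4,6-bis(3-methylbut-2-en-1-yl)-2-(2-methylpropanoyl)cyclohex-2-ene-1,5-dione | CC(C)C(=O)C1=C(O)[C@](C)(CC=C(C)C)C(=O)C(CC=C(C)C)C1=O
F2 | step 4 | (4S)-3-hydroxy-6-[(2E)-4-hydroxy-3-methylbut-2-en-1-yl]-4-methyl-4-(3-methylbut-2-en-1-yl)-2-(2-methylpropanoyl)cyclohex-2-ene-1,5-dione | CC(C)C(=O)C1=C(O)[C@](C)(CC=C(C)C)C(=O)C(C/C=C(\C)CO)C1=O
F3 | step 2 | racemic 3-hydroxy-4-methyl-4-(3-methylbut-2-en-1-yl)-2-(2-methylpropanoyl)cyclohex-2-ene-1,5-dione | CC(C)C(=O)C1=C(O)C(C)(CC=C(C)C)C(=O)CC1=O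
F4 | step 2 | 1-phenylethylammonium salt of the (4S)-dienone enolate (the SMILES omits the configuration of the amine) | CC(C)C(=O)C1=C([O-])[C@](C)(CC=C(C)C)C(=O)CC1=O.CC([NH3+])c1ccccc1
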